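## Retrosynthetic overview
1. The pyran ring is made last. The C3=C4 double bond comes from DDQ dehydrogenation of a chroman, and the O1–aryl bond from an intramolecular Pd-catalysed etherification of a tertiary alcohol, so the C2–O bond is never broken.
2. The C4–aryl bond comes from hydroboration and B-alkyl Suzuki coupling of a linalool-type vinyl carbinol with a 2-bromo-6-alkoxy aryl iodide made from 3-bromo-5-methylphenol.
3. The key disconnection is chromene C2–CH2. An aldol addition of the (S)-lactic acid derived dioxolanone enolate to a cyclohexyl acetaldehyde sets C2, and the extra carbinol is then removed by Barton–McCombie deoxygenation.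
4. The cyclohexyl acetaldehyde comes from 4,4-dimethylcyclohexenone. CBS reduction and Eschenmoser–Claisen chirality transfer set the side-chain stereocentre. Carbonylation, hydrogenation and epimerisation set the trans carboxyl stereocentre.
5. Ring order: the carbocycle and the arene are bought. Only the dihydropyran ring is closed (step 17) and then unsaturated (step 20).

Assumption: the SMILES is read as (1S,2R)-trans in the cyclohexane and (2R) in the chromene, and 1, 10, 20 and all reagents are catalogue items.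

## Route

Step 1
Reactants: 1 4,4-dimethylcyclohex-2-en-1-one
Product: 2 2-iodo-4,4-dimethylcyclohex-2-en-1-one
Conditions: iodine (1.6 equiv), pyridine/CH2Cl2 1:1, 0 °C to rt
Reagents that add atoms: iodine [I][I]
Why: In this Johnson α-iodination (Baylis–Hillman type), pyridine adds reversibly, the enolate is iodinated and pyridine is expelled, so only the α-vinylic position reacts and no stereocentre is formed.

Step 2
Reactants: 2 2-iodo-4,4-dimethylcyclohex-2-en-1-one
Product: 3 (1R)-2-iodo-4,4-dimethylcyclohex-2-en-1-ol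
Conditions: (S)-2-methyl-CBS-oxazaborolidine (10 mol%), BH3·SMe2 (0.7 equiv), THF, −20 °C; MeOH quench
Reagents that add atoms: none
Why: In this Corey–Bakshi–Shibata reduction the iodoalkenyl arm acts as the large group, so the (S)-catalyst gives the (R)-carbinol by clean 1,2-reduction (at least 95% ee expected for α-halo enones).

Step 3
Reactants: 3 (1R)-2-iodo-4,4-dimethylcyclohex-2-en-1-ol
Product: 5 2-[(1S)-2-iodo-6,6-dimethylcyclohex-2-en-1-yl]-N,N-dimethylacetamide, via ketene N,O-acetal 4 (not isolated)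
Conditions: MeC(OMe)2NMe2 (4 equiv), xylenes, 140 °C, MeOH distilled off
Reagents that add atoms: N,N-dimethylacetamide dimethyl acetal COC(C)(OC)N(C)C
Why: The Eschenmoser–Claisen [3,3] shift is suprafacial, so the new C–C bond forms on the face that carried the C–O bond, which sets the side-chain-bearing ring stereocentre of the target.

Step 4
Reactants: 5 2-[(1S)-2-iodo-6,6-dimethylcyclohex-2-en-1-yl]-N,N-dimethylacetamide
Product: 6 methyl (6S)-6-[2-(dimethylamino)-2-oxoethyl]-5,5-dimethylcyclohex-1-ene-1-carboxylate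
Conditions: Pd(OAc)2 (5 mol%), dppf (6 mol%), CO (1 atm), Et3N, MeOH/DMF, 65 °C
Reagents that add atoms: carbon monoxide [C-]#[O+]; methanol CO
Why: In this Heck-type alkoxycarbonylation, zerovalent palladium inserts into the alkenyl iodide, CO inserts and methanolysis gives the enoate without touching the allylic stereocentre.

Step 5
Reactants: 6 methyl (6S)-6-[2-(dimethylamino)-2-oxoethyl]-5,5-dimethylcyclohex-1-ene-1-carboxylate
Product: 8 methyl (1S,2R)-2-[2-(dimethylamino)-2-oxoethyl]-3,3-dimethylcyclohexane-1-carboxylate, via cis ester 7 (not isolated)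
Conditions: H2 (4 bar), 10% Pd/C, MeOH, rt; filter; NaOMe (0.3 equiv), MeOH, 65 °C
Reagents that add atoms: none
Why: Catalytic syn-hydrogenation anti to the side chain gives the cis ester, and base epimerisation of the only acidic stereocentre then gives the diequatorial trans ester (about 9:1, minor cis isomer recycled), which sets the carboxyl-bearing stereocentre.

Step 6
Reactants: 8 methyl (1S,2R)-2-[2-(dimethylamino)-2-oxoethyl]-3,3-dimethylcyclohexane-1-carboxylate
Product: 9 methyl (1S,2R)-3,3-dimethyl-2-(2-oxoethyl)cyclohexane-1-carboxylate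
Conditions: Cp2Zr(H)Cl (1.8 equiv), THF, rt, 30 min; H2O/silica work-up
Reagents that add atoms: none
Why: In this Schwartz-reagent (Georg) amide reduction, hydrozirconation of the tertiary amide gives a stable zirconated hemiaminal that releases the aldehyde only on work-up, and esters are not attacked.

Step 7
Reactants: 10 (S)-lactic acid
Product: 11 (2S,5S)-2-tert-butyl-5-methyl-1,3-dioxolan-4-one
Conditions: pivalaldehyde (1.5 equiv), p-TsOH (cat.), pentane, reflux, Dean–Stark; crystallisation from pentane at −78 °C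
Reagents that add atoms: pivalaldehyde CC(C)(C)C=O
Why: This Seebach acetalisation favours the cis acetal under thermodynamic control (about 4:1) and it is obtained pure by crystallisation, so the lactic acid chirality is stored at the acetal carbon.

Step 8 (key step)
Reactants: 11 (2S,5S)-2-tert-butyl-5-methyl-1,3-dioxolan-4-one; 9 methyl (1S,2R)-3,3-dimethyl-2-(2-oxoethyl)cyclohexane-1-carboxylate
Product: 13 methyl (1S,2R)-2-{2-[(2S,4R)-2-tert-butyl-4-methyl-5-oxo-1,3-dioxolan-4-yl]-2-hydroxyethyl}-3,3-dimethylcyclohexane-1-carboxylate (both carbinol epimers), via lithium enolate 12 (not isolated)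
Conditions: 11 (1.3 equiv), LiN(iPr)2 (commercial solution, 1.35 equiv), THF, −78 °C, 40 min; 9, −78 °C, 2 h; AcOH quench at −78 °C
Reagents that add atoms: none
Why: In this intermolecular aldol addition with self-regeneration of the stereocentre, the aldehyde approaches the planar enolate anti to the tert-butyl group (at least 95:5), which fixes the oxygenated quaternary carbon in the configuration of chromene C2, and the new carbinol centre does not matter because it is removed.

Step 9
Reactants: 13 aldol adduct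
Product: 14 O-phenyl thionocarbonate of 13
Conditions: ClC(S)OPh (2 equiv), DMAP (4 equiv), CH2Cl2, rt to 40 °C
Reagents that add atoms: O-phenyl chlorothionoformate ClC(=S)Oc1ccccc1
Why: This DMAP-catalysed thioacylation (Robins variant) runs under non-basic conditions, so the retro-aldol cleavage that xanthate formation with NaH would cause is avoided.

Step 10
Reactants: 14 O-phenyl thionocarbonate of 13
Product: 15 methyl (1S,2R)-2-{2-[(2S,4R)-2-tert-butyl-4-methyl-5-oxo-1,3-dioxolan-4-yl]ethyl}-3,3-dimethylcyclohexane-1-carboxylate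
Conditions: Bu3SnH (2 equiv), AIBN (0.2 equiv), toluene, 100 °C
Reagents that add atoms: none
Why: In this Barton–McCombie deoxygenation the secondary radical is simply reduced, because β-alkoxy and β-acyl groups do not fragment, so both carbinol epimers converge on one compound with all stereocentres intact.

Step 11
Reactants: 15 deoxygenated dioxolanone
Product: 17 methyl (1S,2R)-2-[(3R)-3,4-dihydroxy-3-methylbutyl]-3,3-dimethylcyclohexane-1-carboxylate, via hydroxy ester 16 (not isolated)
Conditions: K2CO3 (0.2 equiv), MeOH, rt, 1 h; then NaBH4 (5 equiv), 0 °C to rt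
Reagents that add atoms: none
Why: Methanolysis opens the activated acylal, and hydroxyl-assisted borohydride reduction then takes the α-hydroxy ester to the diol while the unactivated, hindered ring ester is inert to NaBH4.

Step 12
Reactants: 17 methyl (1S,2R)-2-[(3R)-3,4-dihydroxy-3-methylbutyl]-3,3-dimethylcyclohexane-1-carboxylate
Product: 18 methyl (1S,2R)-2-[(3R)-3-hydroxy-3-methyl-4-oxobutyl]-3,3-dimethylcyclohexane-1-carboxylate
Conditions: (COCl)2, DMSO, CH2Cl2, −78 °C; Et3N, −78 to 0 °C
Reagents that add atoms: none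
Why: In this Swern oxidation only the primary alcohol can be oxidised, no glycol cleavage occurs, and the α-carbon is quaternary so it cannot epimerise.

Step 13
Reactants: 18 methyl (1S,2R)-2-[(3R)-3-hydroxy-3-methyl-4-oxobutyl]-3,3-dimethylcyclohexane-1-carboxylate
Product: 19 methyl (1S,2R)-2-[(3R)-3-hydroxy-3-methylpent-4-en-1-yl]-3,3-dimethylcyclohexane-1-carboxylate
Conditions: MePPh3Br (3 equiv), KOtBu (2.8 equiv), THF, 0 °C; then 18, 0 °C
Reagents that add atoms: methyltriphenylphosphonium bromide C[P+](c1ccccc1)(c1ccccc1)c1ccccc1.[Br-]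
Why: In this Wittig methylenation excess ylide tolerates the free tertiary hydroxyl (as in linalool syntheses from 2-hydroxy-2-methyl aldehydes) and does not attack the hindered ester.

Step 14
Reactants: 20 3-bromo-5-methylphenol
Product: 21 1-bromo-3-(methoxymethoxy)-5-methylbenzene
Conditions: MOMCl (1.3 equiv), iPr2NEt (1.6 equiv), CH2Cl2, 0 °C to rt
Reagents that add atoms: chloromethyl methyl ether COCCl
Why: O-alkylation of the phenol installs a base-stable group that also directs the next metalation.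

Step 15
Reactants: 21 1-bromo-3-(methoxymethoxy)-5-methylbenzene
Product: 23 1-bromo-2-iodo-3-(methoxymethoxy)-5-methylbenzene, via aryllithium 22 (not isolated)
Conditions: LiN(iPr)2 (commercial solution, 1.1 equiv), THF, −78 °C, 1 h; iodine in THF, −78 °C
Reagents that add atoms: iodine [I][I]
Why: In this directed ortho-metalation the proton between Br and OMOM is by far the most acidic, the amide base does not exchange the bromide, and at −78 °C the anion is iodinated before aryne formation.

Step 16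
Reactants: 19 methyl (1S,2R)-2-[(3R)-3-hydroxy-3-methylpent-4-en-1-yl]-3,3-dimethylcyclohexane-1-carboxylate; 23 1-bromo-2-iodo-3-(methoxymethoxy)-5-methylbenzene
Product: 25 methyl (1S,2R)-2-{(3R)-5-[2-bromo-6-(methoxymethoxy)-4-methylphenyl]-3-hydroxy-3-methylpentyl}-3,3-dimethylcyclohexane-1-carboxylate, via B-alkyl-9-BBN adduct 24 (not isolated)
Conditions: 9-BBN (1.6 equiv B–H), THF, rt, 4 h; then 23 (1.2 equiv), PdCl2(dppf) (5 mol%), 3 M aq K3PO4, DMF, 45 °C
Reagents that add atoms: none
Why: In this anti-Markovnikov hydroboration and B-alkyl Suzuki–Miyaura coupling, boron goes only to the terminal carbon and oxidative addition takes the aryl iodide well before the bromide.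

Step 17
Reactants: 25 bromoaryl tertiary alcohol
Product: 26 methyl (1S,2R)-2-{2-[(2R)-5-(methoxymethoxy)-2,7-dimethyl-3,4-dihydro-2H-chromen-2-yl]ethyl}-3,3-dimethylcyclohexane-1-carboxylate
Conditions: Pd(OAc)2 (5 mol%), 2-(di-tert-butylphosphino)-1,1'-binaphthyl (6 mol%), Cs2CO3 (1.5 equiv), toluene, 80 °C
Reagents that add atoms: none
Why: In this intramolecular Buchwald-type C–O coupling the tertiary alkoxide has no α-hydrogen for β-hydride elimination, and only the aryl–O bond is formed, so the C2 configuration is retained.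

Step 18
Reactants: 26 MOM-protected chroman
Product: 27 methyl (1S,2R)-2-{2-[(2R)-5-hydroxy-2,7-dimethyl-3,4-dihydro-2H-chromen-2-yl]ethyl}-3,3-dimethylcyclohexane-1-carboxylate
Conditions: conc. HCl (cat.), MeOH, 45 °C
Reagents that add atoms: none
Why: The acid-catalysed acetal exchange is done at the acid-stable chroman stage so that the later chromene never meets acid.

Step 19
Reactants: 27 5-hydroxychroman
Product: 28 methyl (1S,2R)-2-{2-[(2R)-5-(tert-butyldimethylsilyloxy)-2,7-dimethyl-3,4-dihydro-2H-chromen-2-yl]ethyl}-3,3-dimethylcyclohexane-1-carboxylate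
Conditions: TBSCl (1.5 equiv), imidazole (3 equiv), DMF, rt
Reagents that add atoms: tert-butyldimethylsilyl chloride CC(C)(C)[Si](C)(C)Cl
Why: Silylation protects the phenol from quinone oxidation, keeps the ring electron-rich and gives a group that is cleaved by base.

Step 20
Reactants: 28 silyl-protected chroman
Product: 29 methyl (1S,2R)-2-{2-[(2R)-5-(tert-butyldimethylsilyloxy)-2,7-dimethyl-2H-chromen-2-yl]ethyl}-3,3-dimethylcyclohexane-1-carboxylate
Conditions: DDQ (1.6 equiv), benzene, 80 °C, dark, argon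
Reagents that add atoms: none
Why: In this DDQ dehydrogenation hydride leaves C4, whose cation is stabilised by both ortho oxygens, and loss of H3 gives the chromene; the aryl methyl group is meta to both oxygens and is not attacked, and C2 is not involved.

Step 21
Reactants: 29 protected chromene ester
Product: 30 (1S,2R)-2-{2-[(2R)-5-hydroxy-2,7-dimethyl-2H-chromen-2-yl]ethyl}-3,3-dimethylcyclohexane-1-carboxylic acid
Conditions: LiOH·H2O (10 equiv), THF/MeOH/H2O 2:1:1, 50 °C, argon, dark; 1 M HCl to pH 4 at 0 °C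
Reagents that add atoms: lithium hydroxide [Li+].[OH-]
Why: Saponification cleaves the aryl silyl ether and the equatorial methyl ester together, the trans acid is the thermodynamic epimer so base cannot erode it, and mild temperature with exclusion of light avoids electrocyclic opening of the chromene.

## Compound list
1 | 4,4-dimethylcyclohex-2-en-1-one | CC1(C)CCC(=O)C=C1 | starting material
2 | 2-iodo-4,4-dimethylcyclohex-2-en-1-one | CC1(C)CCC(=O)C(I)=C1 | intermediate
3 | (1R)-2-iodo-4,4-dimethylcyclohex-2-en-1-ol | O[C@@H]1CCC(C)(C)C=C1I | intermediate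
4 | 1-{[(1R)-2-iodo-4,4-dimethylcyclohex-2-en-1-yl]oxy}-N,N-dimethylethen-1-amine (ketene N,O-acetal) | C=C(N(C)C)O[C@@H]1CCC(C)(C)C=C1I | intermediate
5 | 2-[(1S)-2-iodo-6,6-dimethylcyclohex-2-en-1-yl]-N,N-dimethylacetamide | CN(C)C(=O)C[C@@H]1C(I)=CCCC1(C)C | intermediate
6 | methyl (6S)-6-[2-(dimethylamino)-2-oxoethyl]-5,5-dimethylcyclohex-1-ene-1-carboxylate | CN(C)C(=O)C[C@@H]1C(C(=O)OC)=CCCC1(C)C | intermediate
7 | methyl (1R,2R)-2-[2-(dimethylamino)-2-oxoethyl]-3,3-dimethylcyclohexane-1-carboxylate (cis) | CN(C)C(=O)C[C@@H]1[C@H](C(=O)OC)CCCC1(C)C | intermediate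
8 | methyl (1S,2R)-2-[2-(dimethylamino)-2-oxoethyl]-3,3-dimethylcyclohexane-1-carboxylate (trans) | CN(C)C(=O)C[C@@H]1[C@@H](C(=O)OC)CCCC1(C)C | intermediate
9 | methyl (1S,2R)-3,3-dimethyl-2-(2-oxoethyl)cyclohexane-1-carboxylate | O=CC[C@@H]1[C@@H](C(=O)OC)CCCC1(C)C | intermediate
10 | (S)-lactic acid | C[C@H](O)C(=O)O | starting material
11 | (2S,5S)-2-tert-butyl-5-methyl-1,3-dioxolan-4-one (cis) | C[C@@H]1O[C@H](C(C)(C)C)OC1=O | intermediate
12 | lithium (2S)-2-tert-butyl-5-methyl-1,3-dioxol-4-olate | CC1=C([O-])O[C@@H](C(C)(C)C)O1.[Li+] | intermediate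
13 | methyl (1S,2R)-2-{2-[(2S,4R)-2-tert-butyl-4-methyl-5-oxo-1,3-dioxolan-4-yl]-2-hydroxyethyl}-3,3-dimethylcyclohexane-1-carboxylate (carbinol epimers) | C[C@]1(C(O)C[C@@H]2[C@@H](C(=O)OC)CCCC2(C)C)O[C@H](C(C)(C)C)OC1=O | intermediate
14 | O-phenyl thionocarbonate of 13 | C[C@]1(C(OC(=S)Oc2ccccc2)C[C@@H]2[C@@H](C(=O)OC)CCCC2(C)C)O[C@H](C(C)(C)C)OC1=O | intermediate
15 | methyl (1S,2R)-2-{2-[(2S,4R)-2-tert-butyl-4-methyl-5-oxo-1,3-dioxolan-4-yl]ethyl}-3,3-dimethylcyclohexane-1-carboxylate | C[C@]1(CC[C@@H]2[C@@H](C(=O)OC)CCCC2(C)C)O[C@H](C(C)(C)C)OC1=O | intermediate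
16 | methyl (1S,2R)-2-[(3R)-3-hydroxy-4-methoxy-3-methyl-4-oxobutyl]-3,3-dimethylcyclohexane-1-carboxylate | O[C@](C)(CC[C@@H]1[C@@H](C(=O)OC)CCCC1(C)C)C(=O)OC | intermediate
17 | methyl (1S,2R)-2-[(3R)-3,4-dihydroxy-3-methylbutyl]-3,3-dimethylcyclohexane-1-carboxylate | O[C@](C)(CC[C@@H]1[C@@H](C(=O)OC)CCCC1(C)C)CO | intermediate
18 | methyl (1S,2R)-2-[(3R)-3-hydroxy-3-methyl-4-oxobutyl]-3,3-dimethylcyclohexane-1-carboxylate | O[C@](C)(CC[C@@H]1[C@@H](C(=O)OC)CCCC1(C)C)C=O | intermediate
19 | methyl (1S,2R)-2-[(3R)-3-hydroxy-3-methylpent-4-en-1-yl]-3,3-dimethylcyclohexane-1-carboxylate | O[C@](C)(CC[C@@H]1[C@@H](C(=O)OC)CCCC1(C)C)C=C | intermediate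
20 | 3-bromo-5-methylphenol | Cc1cc(O)cc(Br)c1 | starting material
21 | 1-bromo-3-(methoxymethoxy)-5-methylbenzene | COCOc1cc(C)cc(Br)c1 | intermediate
22 | [2-bromo-6-(methoxymethoxy)-4-methylphenyl]lithium | COCOc1cc(C)cc(Br)c1[Li] | intermediate
23 | 1-bromo-2-iodo-3-(methoxymethoxy)-5-methylbenzene | COCOc1cc(C)cc(Br)c1I | intermediate
24 | methyl (1S,2R)-2-[(3S)-5-(9-borabicyclo[3.3.1]nonan-9-yl)-3-hydroxy-3-methylpentyl]-3,3-dimethylcyclohexane-1-carboxylate (same geometry as 19, descriptor changes by priority only) | O[C@](C)(CC[C@@H]1[C@@H](C(=O)OC)CCCC1(C)C)CCB1C2CCCC1CCC2 | intermediate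
25 | methyl (1S,2R)-2-{(3R)-5-[2-bromo-6-(methoxymethoxy)-4-methylphenyl]-3-hydroxy-3-methylpentyl}-3,3-dimethylcyclohexane-1-carboxylate | O[C@](C)(CC[C@@H]1[C@@H](C(=O)OC)CCCC1(C)C)CCc1c(Br)cc(C)cc1OCOC | intermediate
26 | methyl (1S,2R)-2-{2-[(2R)-5-(methoxymethoxy)-2,7-dimethyl-3,4-dihydro-2H-chromen-2-yl]ethyl}-3,3-dimethylcyclohexane-1-carboxylate | Cc1cc(OCOC)c2c(c1)O[C@](C)(CC[C@@H]1[C@@H](C(=O)OC)CCCC1(C)C)CC2 | intermediate
27 | methyl (1S,2R)-2-{2-[(2R)-5-hydroxy-2,7-dimethyl-3,4-dihydro-2H-chromen-2-yl]ethyl}-3,3-dimethylcyclohexane-1-carboxylate | Cc1cc(O)c2c(c1)O[C@](C)(CC[C@@H]1[C@@H](C(=O)OC)CCCC1(C)C)CC2 | intermediate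
28 | methyl (1S,2R)-2-{2-[(2R)-5-(tert-butyldimethylsilyloxy)-2,7-dimethyl-3,4-dihydro-2H-chromen-2-yl]ethyl}-3,3-dimethylcyclohexane-1-carboxylate | Cc1cc(O[Si](C)(C)C(C)(C)C)c2c(c1)O[C@](C)(CC[C@@H]1[C@@H](C(=O)OC)CCCC1(C)C)CC2 | intermediate
29 | methyl (1S,2R)-2-{2-[(2R)-5-(tert-butyldimethylsilyloxy)-2,7-dimethyl-2H-chromen-2-yl]ethyl}-3,3-dimethylcyclohexane-1-carboxylate | Cc1cc(O[Si](C)(C)C(C)(C)C)c2c(c1)O[C@](C)(CC[C@@H]1[C@@H](C(=O)OC)CCCC1(C)C)C=C2 | intermediate
30 | (1S,2R)-2-{2-[(2R)-5-hydroxy-2,7-dimethyl-2H-chromen-2-yl]ethyl}-3,3-dimethylcyclohexane-1-carboxylic acid (CNP0144010.1) | Cc1cc(O)c2c(c1)O[C@](C)(CC[C@@H]1[C@@H](C(=O)O)CCCC1(C)C)C=C2 | target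

## Counts and risks
Total step count: 21.
Longest linear sequence: 18 (steps 1–6, 8–13, 16–21).

**Step 3 (Claisen bond formation next to the quaternary carbon).**
- Risk: the ketene aminal may eliminate to a diene instead of rearranging.
- The fallback brings in the side chain by a conjugate allylation. It sets out from 2 and comes back at 9.
- Methoxycarbonylation of 2 (Pd(OAc)2, dppf, CO, MeOH, Et3N) gives the doubly activated acceptor methyl 3,3-dimethyl-6-oxocyclohex-1-ene-1-carboxylate F1.
- An enantioselective Hosomi–Sakurai conjugate addition of allyltrimethylsilane follows, under Cu(OTf)2 and (S,S)-tert-butyl-bis(oxazoline). The ligand antipode is chosen so that the product correlates with 9. This gives methyl (1R,2R)-3,3-dimethyl-6-oxo-2-(prop-2-en-1-yl)cyclohexane-1-carboxylate F2.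
- NaH and PhNTf2 convert F2 into methyl (6S)-5,5-dimethyl-6-(prop-2-en-1-yl)-2-(trifluoromethylsulfonyloxy)cyclohex-1-ene-1-carboxylate F3.
- Formate reduction (Pd(OAc)2, PPh3, HCO2H, Et3N) gives methyl (6S)-5,5-dimethyl-6-(prop-2-en-1-yl)cyclohex-1-ene-1-carboxylate F4.
- Mg in MeOH followed by NaOMe equilibration gives methyl (1S,2R)-3,3-dimethyl-2-(prop-2-en-1-yl)cyclohexane-1-carboxylate F5.
- Ozonolysis of the allyl group (O3, then Me2S) gives 9.

**Step 9 (acylation of a carbinol next to a quaternary centre).**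
- Risk: thioacylation may be too slow, or δ-lactonisation onto the ring ester may compete.
- The fallback keeps the aldol but removes the oxygen by elimination and hydrogenation instead of a radical. It sets out from 13 and comes back at 15.
- Martin sulfurane, Ph2S[OC(CF3)2Ph]2, in CH2Cl2 at rt dehydrates 13 towards the only available β-hydrogens. This gives methyl (1S,2R)-2-{(E)-2-[(2S,4R)-2-tert-butyl-4-methyl-5-oxo-1,3-dioxolan-4-yl]ethenyl}-3,3-dimethylcyclohexane-1-carboxylate F6.
- Hydrogenation (H2, 10% Pd/C, EtOAc) gives 15.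

**Step 16 (sp3–sp2 coupling at a doubly ortho-substituted iodide next to a bromide).**
- Risk: slow transmetalation may allow protodeboronation or reaction at the bromide.
- The fallback uses a sterically undemanding alkyne coupling. It sets out from 18 and comes back at 25.
- Ohira–Bestmann homologation of 18 (dimethyl 1-diazo-2-oxopropylphosphonate, K2CO3, MeOH) gives methyl (1S,2R)-2-[(3R)-3-hydroxy-3-methylpent-4-yn-1-yl]-3,3-dimethylcyclohexane-1-carboxylate F7.
- Sonogashira coupling with 23 (PdCl2(PPh3)2, CuI, Et3N, rt) reacts at the iodide only. It gives methyl (1S,2R)-2-{(3R)-5-[2-bromo-6-(methoxymethoxy)-4-methylphenyl]-3-hydroxy-3-methylpent-4-yn-1-yl}-3,3-dimethylcyclohexane-1-carboxylate F8.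
- Saturation of the triple bond over PtO2 (H2, 1 atm, EtOAc), which spares the aryl bromide, gives 25.

## Further compounds
F1 | step 3 | methyl 3,3-dimethyl-6-oxocyclohex-1-ene-1-carboxylate | COC(=O)C1=CC(C)(C)CCC1=O
F2 | step 3 | methyl (1R,2R)-3,3-dimethyl-6-oxo-2-(prop-2-en-1-yl)cyclohexane-1-carboxylate | C=CC[C@@H]1[C@@H](C(=O)OC)C(=O)CCC1(C)C
F3 | step 3 | methyl (6S)-5,5-dimethyl-6-(prop-2-en-1-yl)-2-(trifluoromethylsulfonyloxy)cyclohex-1-ene-1-carboxylate | C=CC[C@@H]1C(C(=O)OC)=C(OS(=O)(=O)C(F)(F)F)CCC1(C)C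
F4 | step 3 | methyl (6S)-5,5-dimethyl-6-(prop-2-en-1-yl)cyclohex-1-ene-1-carboxylate | C=CC[C@@H]1C(C(=O)OC)=CCCC1(C)C
F5 | step 3 | methyl (1S,2R)-3,3-dimethyl-2-(prop-2-en-1-yl)cyclohexane-1-carboxylate | C=CC[C@@H]1[C@@H](C(=O)OC)CCCC1(C)C
F6 | step 9 | methyl (1S,2R)-2-{(E)-2-[(2S,4R)-2-tert-butyl-4-methyl-5-oxo-1,3-dioxolan-4-yl]ethenyl}-3,3-dimethylcyclohexane-1-carboxylate | C[C@]1(/C=C/[C@@H]2[C@@H](C(=O)OC)CCCC2(C)C)O[C@H](C(C)(C)C)OC1=O
F7 | step 16 | methyl (1S,2R)-2-[(3R)-3-hydroxy-3-methylpent-4-yn-1-yl]-3,3-dimethylcyclohexane-1-carboxylate | O[C@](C)(CC[C@@H]1[C@@H](C(=O)OC)CCCC1(C)C)C#C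
F8 | step 16 | methyl (1S,2R)-2-{(3R)-5-[2-bromo-6-(methoxymethoxy)-4-methylphenyl]-3-hydroxy-3-methylpent-4-yn-1-yl}-3,3-dimethylcyclohexane-1-carboxylate | O[C@](C)(CC[C@@H]1[C@@H](C(=O)OC)CCCC1(C)C)C#Cc1c(Br)cc(C)cc1OCOC
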